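## Structural features

The target is a 5-4-5 tricycle: cyclopentane ring A (C1–C5) and cyclopentane ring C (C6–C10) are fused to opposite edges (C1–C5 and C6–C10) of cyclobutane ring B, and an α,β-unsaturated γ-lactone (O–C12(=O)–C11=C7, with C13 as an acetoxymethyl group on C11) is fused to ring C across C6–C7. Both five-membered rings lie on the same (α) face of ring B, so the C10 methyl group, the C6 lactone oxygen and H-1/H-5 all sit on the β face. Seven stereocentres are present: six (C10, C1, C2, C4, C5, C6) form one array around rings A and B, with the quaternary C10 and the fully substituted C6 adjacent on the four-membered ring, and the seventh (C8, tigloyloxy) lies between C7 and C9 on ring C. Fragile elements are the three different esters (two acetates and a conjugated tiglate), the tertiary C4 alcohol, the C8 centre (allylic and γ to the lactone carbonyl), and above all the C6–O bond on the strained ring: as a free alkoxide next to a carbonyl it invites retro-aldol cleavage or α-ketol ring expansion. The real difficulty is the cyclobutane with two adjacent fully substituted carbons, the unfavourable syn disposition of rings A and C, and the differentiation of five oxygen functions. The key step exploits the 1,3-dioxygenation of ring A (C2, C4) and its fusion at C1–C5: with C4 as a ketone and C1=C5 as an olefin, ring A is a 4-alkoxycyclopent-2-enone, the Nazarov product of a ketone flanked by the ring B cyclobutene and a β-alkoxyvinyl group, and the trigonal C1/C5 then accept hydrogen from the face opposite ring C.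

## Logic of the disconnections

33 ⇒ 31 + 32. The C8–O acyl bond is cut last because the tiglate is the group least tolerant of radical hydration, fluoride and base. This leaves a diol whose two hydroxyls differ in class. The forward step must acylate a hindered secondary allylic alcohol without touching the tertiary C4–OH or epimerizing C8.

31 ⇒ 30 ⇒ 29. The C13–O acetyl bond and then the two O–Si bonds (C8, C13) are cut. C8–OH and C13–OH must stay masked while C6 is acylated and C4 is hydrated; one fluoride step then frees both. The demand is primary-selective acetylation in 30.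

29 ⇒ 28. The C4–O bond is cut (hydration of a C4 methylene). Methyl addition to a C4 ketone would come from the convex face and give the wrong epimer, whereas oxygen capture by a C4 radical from that face gives the right one. Keeping C4 as an olefin until here also means 22 has only one free tertiary alcohol. The forward step needs hydrogen-atom transfer to the 1,1-disubstituted olefin only, and β-face trapping.

28 ⇒ 27 ⇒ 22 + 26. The C7=C11 bond (intramolecular olefination) and the C6–O–C12 ester bond are cut. This is the standard reduction of a butenolide to an α-ketol plus a phosphonoacetic acid that already carries C13. The demands are esterification of a hindered tertiary cyclobutanol and a base mild enough for the C8 centre and the β-silyloxy phosphonate.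

26 ⇒ 25 ⇒ 24 ⇒ 23. The ester O–benzyl bond, the O–Si bond and the C11–C13 bond are cut back to a commercial phosphonoacetate. Each forward step must avoid β-elimination to a phosphonoacrylate.

22 ⇒ 21 ⇒ 18. The O–Si bond and then the C8–O bond are cut. C8 is the only enolizable position of the C7 ketone, so regiochemistry is automatic. The demand is oxidant delivery to the convex face and chemoselectivity over the C4 methylene.

18 ⇒ 17 ⇒ 16. The C7 carbonyl is returned to the alcohol level and both O–Si bonds are restored. C7 is carried as a silyl ether from step 3 because it is the stereocontrol element for ring B. The C6 silyl ether must stay until no carbonyl is β to C6.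

16 ⇒ 15 ⇒ 14. The C2–O acetate bond (with inversion) and the C4=CH2 bond are cut. The Nazarov/hydrogenation sequence delivers the 2α-oxygen, so inversion is needed. It is placed after methylenation because a β-hydroxy ketone would eliminate under Mitsunobu conditions.

14 ⇒ 12. The C1–H and C5–H bonds are cut, and the O–benzyl bond is restored. The syn relation of rings A and C is only reachable by adding both hydrogens to a C1=C5 olefin from the face away from ring C. The demand is β-face selectivity and survival of the C2–O bond.

12 ⇒ 10. The C1–C2 bond is cut (key step). One σ-bond closes ring A and sets C2. The forward step demands a 4π closure onto an alkoxy-stabilized terminus and proton loss from C1.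

10 ⇒ 8 + 9, and 8 ⇒ 7 ⇒ 6. The C2–O enol ether bond, the C4–C3 bond and the C4–N bond are cut. Alcohol addition to a terminal ynone gives the E-enol ether reliably. Direct acylation of a simple vinyl ether by an unactivated acyl donor was set aside as undependable.

6 ⇒ 4 + 5. The C5–C6 and C1–C10 bonds of ring B are cut. One step builds the cyclobutene with the acyl carbon already on C5. It replaces a Pauson–Khand / epoxide opening / Wolff contraction / dehydrogenation sequence, whose diazo transfer would have to choose between two methylene groups (C1 and C5) flanking the ring ketone in like environments. The demand is ring closure rather than desilylative Michael addition, anti to the C7 substituent.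

4 ⇒ 3 ⇒ 2 ⇒ 1. The O–Si bonds and the C7–H bond (carbonyl reduction) are cut back to a commodity diosphenol. The only demand is enantioselective reduction.

## Other disconnections considered

Alternative 1: The cut is at C8–C9 and at C10–CH3. In the forward key step the acyl-anion equivalent A2 adds to the exocyclic methylene carbon (C9) of the α-methylene cyclobutanone A1, and the C10 enolate is methylated by A3 from the convex face to give A4.
- In its favour: the three-component conjugate addition–alkylation is established chemistry. Convex-face alkylation sets the quaternary C10 and automatically puts the C9 chain syn to ring A. All ring A stereocentres are in place beforehand.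
- Against it here: A1 is a strained, polymerization-prone acceptor, and A2 may attack the cyclobutanone carbonyl instead. After A4, ring C must still be closed by aldol attack on the cyclobutanone from the concave side, giving a retro-aldol-labile cyclobutanol. C7 must then be turned into the tetrasubstituted butenolide carbon and C8 reduced with control.
- Comparison: on structure the two plans are equal, since both solve the syn-ring problem by convex-face delivery (alkyl to an enolate there, hydrogen to an olefin here). On mechanism Alternative 1 is the better, because its key step needs no new reactivity. On step economy the chosen plan is ahead: it reaches the ring B/C core in four steps, while A1 needs a separate enantioselective ring A synthesis and a longer ring C endgame.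

Alternative 2: The cut is at C1–C5 and C6–C10 at once. In the forward key step, irradiation of the ten-membered trienolide A5 effects a transannular [2+2] cycloaddition to give A6, which is identical with 31.
- In its favour: rings A, B and C and four stereocentres (C1, C5, C6, C10) arise in one step. The parent hydrocarbon ring system is known to photocyclize in this sense. Only tigloylation would remain.
- Against it here: A5 needs a ten-membered ring with two ring-cis olefins, three stereocentres and an enol-lactone diene. The reacting conformer (parallel rather than crossed olefins, correct faces relative to C2, C4 and C8) is not controlled by anything obvious, and E/Z photoisomerization and lactone-diene photochemistry compete.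
- Comparison: after the key step this alternative is clearly the better (one step against sixteen). Its reaction type also has closer precedent than the Nazarov step. The chosen plan is stronger on structure, because each stereocentre is set by a separate, analysable event and the precursor is short, whereas all of Alternative 2 rests on one conformationally uncontrolled photoreaction of a hard-to-make macrocycle.

Alternative 3: The cut is at C6–C10. In the forward key step, irradiation of the ring-A-fused tropolone ether A7 causes disrotatory 4π closure to the bicyclo[3.2.0]heptadienone A8.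
- In its favour: the photoisomerization of tropolone ethers is classical chemistry. A8 already holds the C6 oxygen, the C10 methyl group, the C7 ketone and a C8=C9 enone as a handle for C8 oxygenation. Its ring A enone allows the same convex-face hydrogenation as 12.
- Against it here: the only stereocentre of A7 is the remote C2, so facial control over C6/C10 is weak and no absolute control comes from the reaction itself. Secondary photorearrangement of the product is a known risk. A7 needs its own multistep synthesis, and C1=C5 must later be reduced selectively beside C8=C9.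
- Comparison: on mechanism Alternative 3 is the better (a known photoreaction against an unprecedented Nazarov case). On ring C functionality it is at least the equal of 12. The chosen plan is better on stereocontrol (C6/C10 follow from a catalyst-set C7 centre) and probably equal on overall step count.

Key step: step 8

Remarks on the chemistry (assumptions and corrections):
- Target numbering is used for all intermediates. β is the side of the C10 methyl group and the C6 oxygen; α is the side of ring B on which ring C lies.
- The oxazaborolidine reduction is assumed to follow the usual model (siloxyvinyl carbon as the large group), and the [2+2] addition is assumed to occur anti to the C7 siloxy group. Should either sense be reversed, the antipodal catalyst is used in step 2, since C7 is later oxidized.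
- Precursor design: silyl ethers at C6 and C7 replace a methoxymethyl ether and a dioxolane (acetals ionize under the Lewis acid of step 8), and C7 stays at the alcohol level until step 13.
- A check of the descriptors shows that the Nazarov product must carry the 2α (R) ether when closure occurs on the β lobe of C1 with an E-enol ether, so C2 has to be inverted later (step 11).

## Route

Step 1
Reactants: 1 cyclotene (2-hydroxy-3-methylcyclopent-2-en-1-one)
Product: 2 2-[(tert-butyldimethylsilyl)oxy]-3-methylcyclopent-2-en-1-one
Conditions: TBSCl, imidazole, DMF, 23 °C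
Reagents that add atoms: tert-butyldimethylsilyl chloride, CC(C)(C)[Si](C)(C)Cl
Why: O-silylation of the enolized 1,2-dione; only the enol oxygen reacts, which fixes C6 as the future silyl enol ether carbon and leaves C7 as the sole carbonyl.

Step 2
Reactants: 2 siloxy enone
Product: 3 (S)-2-[(tert-butyldimethylsilyl)oxy]-3-methylcyclopent-2-en-1-ol
Conditions: (R)-1-methyl-3,3-diphenyltetrahydro-1H,3H-pyrrolo[1,2-c][1,3,2]oxazaborole (10 mol%), catecholborane, toluene, −78 °C; aq. NaHCO3
Reagents that add atoms: none
Why: Corey–Bakshi–Shibata reduction; with the siloxyvinyl carbon as the large group and the ring CH2 as the small one, the (R)-catalyst should deliver hydride to give the (S)-carbinol at C7, and catecholborane avoids hydroboration of the enol ether.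

Step 3
Reactants: 3 (S)-allylic alcohol
Product: 4 (S)-1,2-bis[(tert-butyldimethylsilyl)oxy]-3-methylcyclopent-2-ene
Conditions: TBSCl, imidazole, DMF, 23 °C
Reagents that add atoms: tert-butyldimethylsilyl chloride, CC(C)(C)[Si](C)(C)Cl
Why: Standard silylation of a secondary allylic alcohol under mild base that leaves the acid-labile silyl enol ether intact; the bulky C7 silyl ether becomes the control element for step 4.

Step 4
Reactants: 4 bis-silyl enol ether; 5 methyl propiolate
Product: 6 methyl 1,2-bis[(tert-butyldimethylsilyl)oxy]-5-methylbicyclo[3.2.0]hept-6-ene-7-carboxylate (target numbering: ester on C5, C1=C5 olefin, 6β-OTBS, 7β-OTBS, 10β-CH3)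
Conditions: Tf2NH (2 mol%), CH2Cl2, −78 °C
Reagents that add atoms: none
Why: Acid-catalysed [2+2] cycloaddition of a silyl enol ether with a propiolate (Mukaiyama–Michael attack of C10 on the alkyne terminus, then closure of the allenoate α-carbon C5 onto the C6 silyloxocarbenium ion), which puts the ester carbon on C5 next to C6. The cis ring fusion is enforced by the four-membered ring and both bonds should form anti to the pseudoaxial C7 siloxy group, so (S)-C7 sets C6 and C10.

Step 5
Reactants: 6 cyclobutene ester
Product: 7 N-methoxy-N-methylamide of 6 (Weinreb amide at C4)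
Conditions: MeNHOMe·HCl, i-PrMgCl, THF, −20 → 0 °C
Reagents that add atoms: N,O-dimethylhydroxylamine hydrochloride, CNOC.Cl
Why: Ester-to-Weinreb-amide exchange with the chloromagnesium amide; attack at the ester carbonyl is preferred to conjugate addition at the trisubstituted cyclobutene, and the C6 silyl ether stays on (its loss would open ring B by retro-aldol).

Step 6
Reactants: 7 Weinreb amide
Product: 8 cyclobutenyl ethynyl ketone (C4 ketone, C3≡C2 alkyne)
Conditions: HC≡CMgBr, THF, 0 °C; aq. NH4Cl
Reagents that add atoms: ethynylmagnesium bromide, C#C[Mg]Br
Why: Weinreb ketone synthesis; the chelated tetrahedral intermediate prevents over-addition and releases the cross-conjugated ynone only on work-up.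

Step 7
Reactants: 8 ynone; 9 benzyl alcohol
Product: 10 cyclobutenyl (E)-2-(benzyloxy)vinyl ketone (Nazarov precursor)
Conditions: PMe3 (10 mol%), CH2Cl2, 0 °C
Reagents that add atoms: none
Why: Phosphine-catalysed oxa-Michael addition of an alcohol to a terminal ynone, which gives the (E)-β-alkoxyvinyl ketone; the ynone terminus is far more electrophilic than the cyclobutene carbon C1.

Step 8
Reactants: 10 cyclobutenyl benzyloxyvinyl ketone
Product: 12 tricyclic enone (C4 ketone; C1=C5 olefin; 2α-benzyloxy; 6β,7β-bis-OTBS; 10β-methyl), via oxyallyl cation 11 (not isolated)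
Conditions: Cu(OTf)2 (1.0 equiv), 2,6-di-tert-butyl-4-methylpyridine, ClCH2CH2Cl, 23 → 60 °C
Reagents that add atoms: none
Why: Proposed new method: Cu(OTf)2 binds the C4 carbonyl oxygen of 10 and turns the dienone into a 3-oxidopentadienyl cation (C1=C5–C4–C3=C2) whose C2 terminus is an oxocarbenium carbon; conrotatory 4π electrocyclization joins C1 to C2 to give oxyallyl cation 11, and removal of the C1 proton by the hindered pyridine restores the conjugated C1=C5 bond of 12. The closest known reaction type is the Lewis-acid-catalysed Nazarov cyclization of heteroatom-polarized divinyl ketones, in which a cyclobutenyl arm and a β-alkoxy terminus have not been combined. Ring A (five-membered) is closed by a thermal conrotatory 4π electrocyclization that forms one σ-bond, C1–C2. The only new stereocentre, C2, is set by torquoselectivity: in the E-enol ether the benzyloxy group is the outside substituent, and bonding to the β lobe of C1 (away from ring C) turns it to the α face, giving the (R)-centre. Two selectivities are needed: the sense of conrotation, which the folded ring C should secure by shielding the α face of C1, and loss of the C1 proton rather than the C2 proton, which is favoured because the charge of 11 sits mainly on the tertiary C5 terminus while C3 is deactivated by the adjacent C2–O bond. The oxygen donor stabilizes the open cation and so slows closure (ring opening of alkoxy-substituted oxyallyl cations is known); this is offset by release of cyclobutene strain when C1 pyramidalizes and by irreversible proton loss. Silyl ethers are used because they survive the Lewis acid, and C6 must stay capped because its free alkoxide would cleave the C5–C6 bond.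

Step 9
Reactants: 12 tricyclic enone
Product: 14 1β-H,5β-H-2α-hydroxy-4-ketone (6β,7β-bis-OTBS), via benzyl ether ketone 13 (not isolated)
Conditions: H2 (1 atm), Pd/C, EtOAc, 23 °C
Reagents that add atoms: none
Why: Heterogeneous hydrogenation of the strained, conjugated tetrasubstituted olefin, followed by benzyl ether hydrogenolysis; syn delivery of both hydrogens to the β face (opposite ring C and the 2α-benzyloxy group) sets C1 and C5 and folds ring A onto the α face, syn to ring C.

Step 10
Reactants: 14 hydroxy ketone
Product: 15 4-methylene-2α-alcohol
Conditions: Zn, CH2Br2, TiCl4 (pre-formed reagent), THF/CH2Cl2, 0 → 23 °C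
Reagents that add atoms: dibromomethane, BrCBr
Why: Takai–Lombardo methylenation; the non-basic zinc/titanium reagent olefinates the hindered, enolizable C4 ketone without β-elimination or retro-aldol of the β-hydroxy ketone and tolerates the free hydroxyl and the silyl ethers.

Step 11
Reactants: 15 2α-alcohol
Product: 16 2β-acetate
Conditions: AcOH, PPh3, DIAD, toluene, 0 → 23 °C
Reagents that add atoms: acetic acid, CC(O)=O
Why: Mitsunobu esterification; acetate displaces the activated 2α-oxyphosphonium group from the open convex (β) face with inversion, and with C4 no longer a carbonyl the elimination open to a β-hydroxy ketone is shut off.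

Step 12
Reactants: 16 bis-silyl ether
Product: 17 6β,7β-diol
Conditions: HF·pyridine, pyridine, THF, 0 → 23 °C
Reagents that add atoms: none
Why: Buffered fluoride cleavage of both TBS ethers spares the acetate and the exocyclic olefin; the C6 hydroxyl is released only now that no carbonyl is β to it.

Step 13
Reactants: 17 diol
Product: 18 6β-hydroxy-7-ketone (α-ketol)
Conditions: Dess–Martin periodinane, NaHCO3, CH2Cl2, 0 → 23 °C
Reagents that add atoms: none
Why: Dess–Martin oxidation of the secondary C7 alcohol; the tertiary C6 alcohol cannot be oxidized, and the buffered neutral medium avoids α-ketol rearrangement and glycol cleavage.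

Step 14
Reactants: 18 α-ketol
Product: 21 6β,8β-dihydroxy-7-ketone, via bis-silyl enol ether 19 (not isolated), via siloxy epoxide 20 (not isolated)
Conditions: TMSOTf, Et3N, CH2Cl2, −78 → 0 °C; DMDO, acetone, −78 °C; citric acid, MeOH, 0 °C
Reagents that add atoms: dimethyldioxirane, CC1(C)OO1
Why: Rubottom oxidation; C8 is the only enolizable position of the C7 ketone, and the electron-rich silyl enol ether is epoxidized far faster than the C4 methylene. The oxidant should approach the convex β face of ring C (the α face lies inside the fold over ring A), setting 8β-OH.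

Step 15
Reactants: 21 dihydroxy ketone
Product: 22 8β-triethylsilyl ether (6β-OH free)
Conditions: TESCl, imidazole, CH2Cl2, −20 °C
Reagents that add atoms: chlorotriethylsilane, CC[Si](Cl)(CC)CC
Why: Selective silylation of the secondary C8 alcohol; the tertiary ring-fusion C6 alcohol is too hindered for a trialkylsilyl chloride under these conditions.

Step 16
Reactants: 23 benzyl 2-(diethoxyphosphoryl)acetate
Product: 24 benzyl 2-(diethoxyphosphoryl)-3-hydroxypropanoate (racemic)
Conditions: (CH2O)n (1.0 equiv), piperidine (cat.), THF, 60 °C
Reagents that add atoms: paraformaldehyde (as formaldehyde), C=O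
Why: Amine-catalysed aldol-type hydroxymethylation of the phosphonoacetate; one equivalent of formaldehyde and a weak base stop the sequence before olefination by a second formaldehyde.

Step 17
Reactants: 24 hydroxymethyl phosphonate
Product: 25 benzyl 3-[(tert-butyldimethylsilyl)oxy]-2-(diethoxyphosphoryl)propanoate
Conditions: TBSCl, imidazole, DMF, 23 °C
Reagents that add atoms: tert-butyldimethylsilyl chloride, CC(C)(C)[Si](C)(C)Cl
Why: Routine silylation of a primary alcohol; the silyloxy group is a poor leaving group, which suppresses β-elimination to the phosphonoacrylate in the later olefination.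

Step 18
Reactants: 25 benzyl ester
Product: 26 3-[(tert-butyldimethylsilyl)oxy]-2-(diethoxyphosphoryl)propanoic acid
Conditions: H2 (1 atm), Pd/C, EtOAc, 23 °C
Reagents that add atoms: none
Why: Neutral hydrogenolysis of the benzyl ester frees the acid without the base that would trigger β-elimination of the silyloxy group.

Step 19
Reactants: 22 α-ketol silyl ether; 26 phosphono acid
Product: 27 C6 ester of 22 with 26 (two epimers at the phosphonate carbon)
Conditions: DIC, 4-(dimethylamino)pyridine, CH2Cl2, 0 → 40 °C
Reagents that add atoms: none
Why: Steglich esterification; the C6 hydroxyl is the only free alcohol in 22 (C8 is silylated, C4 is still an olefin), so no selection between tertiary alcohols is needed.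

Step 20
Reactants: 27 keto phosphonate
Product: 28 butenolide (C7=C11; C13 as CH2OTBS; 8β-OTES; 4-methylene; 2β-OAc)
Conditions: LiCl, DBU, MeCN, 0 → 23 °C
Reagents that add atoms: none
Why: Intramolecular Horner–Wadsworth–Emmons olefination under Masamune–Roush conditions; the lithium-chelated phosphonate carbanion (more acidic than C8–H) attacks the C7 ketone in a five-membered closure and forms the C7=C11 butenolide, and the stereocentre at the phosphonate carbon disappears.

Step 21
Reactants: 28 methylene butenolide
Product: 29 4β-hydroxy-4α-methyl butenolide
Conditions: Co(acac)2 (20 mol%), PhSiH3, O2 (1 atm), i-PrOH/THF, 0 → 23 °C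
Reagents that add atoms: dioxygen, O=O
Why: Mukaiyama hydration; hydrogen-atom transfer to the 1,1-disubstituted olefin gives the tertiary C4 radical, which is trapped by O2 on the convex β face of ring A to give 4β-OH/4α-CH3. The tetrasubstituted, electron-poor butenolide olefin should be inert to the cobalt hydride.

Step 22
Reactants: 29 bis-silyl ether
Product: 30 4β,8β,13-triol 2β-acetate
Conditions: HF·pyridine, pyridine, THF, 0 → 23 °C
Reagents that add atoms: none
Why: Buffered fluoride cleavage of the secondary TES and primary TBS ethers; the esters, the butenolide and the tertiary alcohol are stable to these conditions.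

Step 23
Reactants: 30 triol
Product: 31 2β,13-diacetate 4β,8β-diol
Conditions: AcCl, 2,4,6-collidine, CH2Cl2, −78 °C
Reagents that add atoms: acetyl chloride, CC(Cl)=O
Why: Low-temperature acetylation with a hindered pyridine base discriminates the primary allylic C13 alcohol from the hindered secondary C8 and tertiary C4 alcohols.

Step 24
Reactants: 31 diol; 32 tiglic acid
Product: 33 CNP0210373.1 (target)
Conditions: 32, 2,4,6-trichlorobenzoyl chloride, Et3N, toluene, 23 °C; then 31, 4-(dimethylamino)pyridine, 40 °C
Reagents that add atoms: none
Why: Yamaguchi esterification; the mixed anhydride acylates the secondary C8 alcohol with retention while the tertiary C4 alcohol does not react, and the (E)-tiglate is the stable geometric isomer under these conditions.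

## Compound list

1 | cyclotene (2-hydroxy-3-methylcyclopent-2-en-1-one) | CC1=C(O)C(=O)CC1 | starting material
2 | 2-[(tert-butyldimethylsilyl)oxy]-3-methylcyclopent-2-en-1-one | CC1=C(O[Si](C)(C)C(C)(C)C)C(=O)CC1 | intermediate
3 | (S)-2-[(tert-butyldimethylsilyl)oxy]-3-methylcyclopent-2-en-1-ol | O[C@H]1CCC(C)=C1O[Si](C)(C)C(C)(C)C | intermediate
4 | (S)-1,2-bis[(tert-butyldimethylsilyl)oxy]-3-methylcyclopent-2-ene | CC(C)(C)[Si](C)(C)O[C@H]1CCC(C)=C1O[Si](C)(C)C(C)(C)C | intermediate
5 | methyl propiolate | C#CC(=O)OC | starting material
6 | methyl 1,2-bis[(tert-butyldimethylsilyl)oxy]-5-methylbicyclo[3.2.0]hept-6-ene-7-carboxylate (cis-fused; both siloxy groups and the methyl group β; C7 S) | C1C[C@]2(C)C=C(C(=O)OC)[C@]2(O[Si](C)(C)C(C)(C)C)[C@H]1O[Si](C)(C)C(C)(C)C | intermediate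
7 | N-methoxy-N-methylamide corresponding to 6 | C1C[C@]2(C)C=C(C(=O)N(C)OC)[C@]2(O[Si](C)(C)C(C)(C)C)[C@H]1O[Si](C)(C)C(C)(C)C | intermediate
8 | ethynyl ketone corresponding to 7 (1-(bicycloheptenyl)prop-2-yn-1-one) | C1C[C@]2(C)C=C(C(=O)C#C)[C@]2(O[Si](C)(C)C(C)(C)C)[C@H]1O[Si](C)(C)C(C)(C)C | intermediate
9 | benzyl alcohol | OCc1ccccc1 | starting material
10 | (E)-3-(benzyloxy)-1-(bicycloheptenyl)prop-2-en-1-one, Nazarov precursor (6β,7β-bis-OTBS, 10β-methyl) | C1C[C@]2(C)C=C(C(=O)/C=C/OCc3ccccc3)[C@]2(O[Si](C)(C)C(C)(C)C)[C@H]1O[Si](C)(C)C(C)(C)C | intermediate
11 | oxyallyl cation after C1–C2 closure, drawn without copper (1α-H, 2α-benzyloxy) | C1C[C@]2(C)[C@H]3[C@H](OCc4ccccc4)C=C([O-])[C+]3[C@]2(O[Si](C)(C)C(C)(C)C)[C@H]1O[Si](C)(C)C(C)(C)C | intermediate (not isolated)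
12 | tricyclic enone: C4 ketone, C1=C5 olefin, (2R) 2α-benzyloxy, 6β,7β-bis-OTBS, 10β-methyl | C1C[C@]2(C)C3=C(C(=O)C[C@H]3OCc4ccccc4)[C@]2(O[Si](C)(C)C(C)(C)C)[C@H]1O[Si](C)(C)C(C)(C)C | intermediate
13 | saturated ketone: 1β-H, 5β-H, 2α-benzyloxy, C4 ketone | C1C[C@]2(C)[C@@H]3[C@H](OCc4ccccc4)CC(=O)[C@@H]3[C@]2(O[Si](C)(C)C(C)(C)C)[C@H]1O[Si](C)(C)C(C)(C)C | intermediate (not isolated)
14 | 2α-hydroxy-4-ketone (1β-H, 5β-H, 6β,7β-bis-OTBS) | C1C[C@]2(C)[C@@H]3[C@H](O)CC(=O)[C@@H]3[C@]2(O[Si](C)(C)C(C)(C)C)[C@H]1O[Si](C)(C)C(C)(C)C | intermediate
15 | 4-methylene-2α-alcohol | C1C[C@]2(C)[C@@H]3[C@H](O)CC(=C)[C@@H]3[C@]2(O[Si](C)(C)C(C)(C)C)[C@H]1O[Si](C)(C)C(C)(C)C | intermediate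
16 | 4-methylene-2β-acetate | C1C[C@]2(C)[C@@H]3[C@@H](OC(C)=O)CC(=C)[C@@H]3[C@]2(O[Si](C)(C)C(C)(C)C)[C@H]1O[Si](C)(C)C(C)(C)C | intermediate
17 | 6β,7β-diol (2β-acetate, 4-methylene) | C1C[C@]2(C)[C@@H]3[C@@H](OC(C)=O)CC(=C)[C@@H]3[C@]2(O)[C@H]1O | intermediate
18 | 6β-hydroxy-7-ketone | C1C[C@]2(C)[C@@H]3[C@@H](OC(C)=O)CC(=C)[C@@H]3[C@]2(O)C1=O | intermediate
19 | 6β-OTMS, C7(OTMS)=C8 silyl enol ether | C[Si](C)(C)OC1=CC[C@]2(C)[C@@H]3[C@@H](OC(C)=O)CC(=C)[C@@H]3[C@]12O[Si](C)(C)C | intermediate (not isolated)
20 | 7β,8β-epoxide of 19 (7-OTMS α) | C[Si](C)(C)O[C@@]14O[C@H]4C[C@]2(C)[C@@H]3[C@@H](OC(C)=O)CC(=C)[C@@H]3[C@]12O[Si](C)(C)C | intermediate (not isolated)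
21 | 6β,8β-dihydroxy-7-ketone | O[C@H]1C[C@]2(C)[C@@H]3[C@@H](OC(C)=O)CC(=C)[C@@H]3[C@]2(O)C1=O | intermediate
22 | 8β-triethylsilyloxy-6β-hydroxy-7-ketone | CC[Si](CC)(CC)O[C@H]1C[C@]2(C)[C@@H]3[C@@H](OC(C)=O)CC(=C)[C@@H]3[C@]2(O)C1=O | intermediate
23 | benzyl 2-(diethoxyphosphoryl)acetate | CCOP(=O)(OCC)CC(=O)OCc1ccccc1 | starting material
24 | benzyl 2-(diethoxyphosphoryl)-3-hydroxypropanoate (racemic) | CCOP(=O)(OCC)C(CO)C(=O)OCc1ccccc1 | intermediate
25 | benzyl 3-[(tert-butyldimethylsilyl)oxy]-2-(diethoxyphosphoryl)propanoate (racemic) | CCOP(=O)(OCC)C(CO[Si](C)(C)C(C)(C)C)C(=O)OCc1ccccc1 | intermediate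
26 | 3-[(tert-butyldimethylsilyl)oxy]-2-(diethoxyphosphoryl)propanoic acid (racemic) | CCOP(=O)(OCC)C(CO[Si](C)(C)C(C)(C)C)C(=O)O | intermediate
27 | C6 ester of 22 with 26 (epimers at the phosphonate carbon) | CC[Si](CC)(CC)O[C@H]1C[C@]2(C)[C@@H]3[C@@H](OC(C)=O)CC(=C)[C@@H]3[C@]2(OC(=O)C(CO[Si](C)(C)C(C)(C)C)P(=O)(OCC)OCC)C1=O | intermediate
28 | butenolide: 13-OTBS, 8β-OTES, 4-methylene, 2β-OAc | CC[Si](CC)(CC)O[C@H]1C[C@]2(C)[C@@H]3[C@@H](OC(C)=O)CC(=C)[C@@H]3[C@@]23OC(=O)C(CO[Si](C)(C)C(C)(C)C)=C13 | intermediate
29 | butenolide: 4β-OH, 4α-CH3, 13-OTBS, 8β-OTES, 2β-OAc | CC[Si](CC)(CC)O[C@H]1C[C@]2(C)[C@@H]3[C@@H](OC(C)=O)C[C@@](C)(O)[C@@H]3[C@@]23OC(=O)C(CO[Si](C)(C)C(C)(C)C)=C13 | intermediate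
30 | 4β,8β,13-triol 2β-acetate | O[C@H]1C[C@]2(C)[C@@H]3[C@@H](OC(C)=O)C[C@@](C)(O)[C@@H]3[C@@]23OC(=O)C(CO)=C13 | intermediate
31 | 8-O-destigloyl target (2β,13-diacetate, 4β,8β-diol) | O[C@H]1C[C@]2(C)[C@@H]3[C@@H](OC(C)=O)C[C@@](C)(O)[C@@H]3[C@@]23OC(=O)C(COC(C)=O)=C13 | intermediate
32 | tiglic acid ((E)-2-methylbut-2-enoic acid) | C/C=C(\C)C(=O)O | starting material
33 | CNP0210373.1 | C/C=C(\C)C(=O)O[C@H]1C[C@]2(C)[C@@H]3[C@@H](OC(C)=O)C[C@@](C)(O)[C@@H]3[C@@]23OC(=O)C(COC(C)=O)=C13 | target

## Step count and least certain steps

Total: 24 steps. Longest linear sequence: 21 steps (steps 1–15 and 19–24, from 1); steps 16–18 make the side-chain acid 26.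

Step 8 (key step). Two things are most likely to go wrong. First, the electrocyclization may fail to compete: the benzyloxy group makes the open cation the thermodynamic sink, and forcing conditions risk Lewis-acid debenzylation. Second, the cation may terminate by loss of the C2 proton instead of the C1 proton. That would leave C1 as an sp3 centre fixed by the closure, with ring A on the wrong face, and give a vinylogous ester. The fallback uses known chemistry, sets out from 4 and returns at 12:
- (R)-4-(Benzyloxy)cyclopent-2-en-1-one F1 is made from commercial (R)-4-hydroxycyclopent-2-en-1-one and benzyl trichloroacetimidate.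
- F1 is irradiated (350 nm, CH2Cl2, −40 °C) with an excess of 4. The head-to-tail enone–enol ether [2+2] photocycloaddition joins C5 to C6 and C1 to C10, anti to the C7 siloxy group, and gives the saturated tricyclic ketone F2. Its C1/C5 configuration (ring A expected anti to ring C) does not matter.
- Thermodynamic enol silylation (TMSCl, NaI, Et3N, MeCN) gives the C4=C5 trimethylsilyl enol ether F3.
- Saegusa–Ito oxidation (Pd(OAc)2, MeCN; DDQ if palladium finds no syn hydrogen at C1) re-forms the C1=C5 olefin and gives 12, after which step 9 applies unchanged.

Step 4. The most likely failure is desilylative Michael addition without ring closure, or retro-aldol opening of the strained donor–acceptor cyclobutene, because the zwitterion from a tetrasubstituted enol ether closes slowly. Incomplete facial bias from C7 would in addition erode enantiopurity once C7 is oxidized. The fallback sets out from 4 and returns at 6: 4 and methyl acrylate under the same acid catalysis give the more robust cyclobutane ester F4; LDA then PhSeBr gives the C5 selenide F5; oxidation with H2O2 and syn elimination toward C1 gives 6.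

Step 9. The likely failures are hydrogen delivery to the α face (the β face carries the C10 methyl and C6 siloxy groups) and hydrogenolysis of the allylic, γ-keto C2–O bond before the olefin is saturated. The fallback sets out from 12 and returns at 14 through 13: conjugate reduction with [(Ph3P)CuH]6 (benzene, then H2O) places hydride on C1 anti to the adjacent 2α-benzyloxy group, and the enolate is protonated to the only possible cis-fused ketone 13. A separate hydrogenolysis (H2, Pd/C) on the now saturated system gives 14.

Step 14. The likely failure is approach of the oxidant from the α face (wrong C8 epimer), since the β face carries the C6 siloxy and C10 methyl groups; competing epoxidation of the C4 methylene is a smaller risk. The fallback sets out from 18 and returns at 21: the 8α-hydroxy ketone F6 is inverted by Mitsunobu reaction with chloroacetic acid to the 8β-chloroacetate F7, and thiourea with NaHCO3 in EtOH removes the chloroacetyl group without touching the C2 acetate, giving 21.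

Step 19. The likely failure is slow acylation of the hindered tertiary C6 alcohol by the α-branched acid, overtaken by base-promoted α-ketol rearrangement of the cyclobutanol (ring expansion by migration of C5 to C7). The fallback sets out from 26 and returns at 27: 26 is converted with (COCl)2 and catalytic DMF into the acid chloride F8, which with Et3N in the presence of 22 forms the phosphoryl ketene F9; ketene addition to the tertiary alcohol gives 27 by a path much less sensitive to steric hindrance.

## Further compounds

F1 | step 8 | (R)-4-(benzyloxy)cyclopent-2-en-1-one | O=C1C[C@@H](OCc2ccccc2)C=C1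
F2 | step 8 | [2+2] photoadduct: saturated tricyclic C4 ketone, 1α-H, 5α-H, (2R)-benzyloxy, 6β,7β-bis-OTBS, 10β-methyl | C1C[C@]2(C)[C@H]3[C@H](OCc4ccccc4)CC(=O)[C@H]3[C@]2(O[Si](C)(C)C(C)(C)C)[C@H]1O[Si](C)(C)C(C)(C)C
F3 | step 8 | C4=C5 trimethylsilyl enol ether of F2 | C1C[C@]2(C)[C@H]3[C@H](OCc4ccccc4)CC(O[Si](C)(C)C)=C3[C@]2(O[Si](C)(C)C(C)(C)C)[C@H]1O[Si](C)(C)C(C)(C)C
F4 | step 4 | methyl 1,2-bis[(tert-butyldimethylsilyl)oxy]-5-methylbicyclo[3.2.0]heptane-7-carboxylate (ester α, trans to the C6 siloxy group) | C1C[C@]2(C)C[C@H](C(=O)OC)[C@]2(O[Si](C)(C)C(C)(C)C)[C@H]1O[Si](C)(C)C(C)(C)C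
F5 | step 4 | C5 phenylselenide of F4 | C1C[C@]2(C)C[C@]([Se]c3ccccc3)(C(=O)OC)[C@]2(O[Si](C)(C)C(C)(C)C)[C@H]1O[Si](C)(C)C(C)(C)C
F0 | step 9 | none | none
F6 | step 14 | 8α-hydroxy epimer of 21 | O[C@@H]1C[C@]2(C)[C@@H]3[C@@H](OC(C)=O)CC(=C)[C@@H]3[C@]2(O)C1=O
F7 | step 14 | 8β-chloroacetate of 21 | ClCC(=O)O[C@H]1C[C@]2(C)[C@@H]3[C@@H](OC(C)=O)CC(=C)[C@@H]3[C@]2(O)C1=O
F8 | step 19 | 3-[(tert-butyldimethylsilyl)oxy]-2-(diethoxyphosphoryl)propanoyl chloride | CCOP(=O)(OCC)C(CO[Si](C)(C)C(C)(C)C)C(Cl)=O
F9 | step 19 | [(tert-butyldimethylsilyl)oxymethyl](diethoxyphosphoryl)ketene | CCOP(=O)(OCC)C(CO[Si](C)(C)C(C)(C)C)=C=O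
A1 | alternative 1 | α-methylene cyclobutanone with ring A (2-OTBS, 4-OTES, 4-methyl) | C=C1[C@@H]2[C@@H](O[Si](C)(C)C(C)(C)C)C[C@@](C)(O[Si](CC)(CC)CC)[C@@H]2C1=O
A2 | alternative 1 | 2-lithio-2-methyl-1,3-dithiane | [Li]C1(C)SCCCS1
A3 | alternative 1 | iodomethane | CI
A4 | alternative 1 | C10-quaternary cyclobutanone with dithiane chain | CC1(SCCCS1)C[C@]2(C)[C@@H]3[C@@H](O[Si](C)(C)C(C)(C)C)C[C@@](C)(O[Si](CC)(CC)CC)[C@@H]3C2=O
A5 | alternative 2 | 2,13-diacetoxy-4,8-dihydroxygermacra-1(10),5,7(11)-trien-12,6-olide (both ring olefins ring-cis) | CC(=O)O[C@@H]1/C=C(C)\C[C@H](O)C2=C(COC(C)=O)C(=O)O/C2=C/[C@](C)(O)C1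
A6 | alternative 2 | 8-hydroxy 5-4-5 tetracycle (identical with 31) | O[C@H]1C[C@]2(C)[C@@H]3[C@@H](OC(C)=O)C[C@@](C)(O)[C@@H]3[C@@]23OC(=O)C(COC(C)=O)=C13
A7 | alternative 3 | ring-A-fused 2-benzyloxy-5-methyltropone (2-OTBS on ring A) | O=C1C=CC(C)=C2[C@H](O[Si](C)(C)C(C)(C)C)CC(=O)C2=C1OCc3ccccc3
A8 | alternative 3 | tricyclic bicyclo[3.2.0]heptadienone | O=C1C=C[C@]2(C)C3=C([C@]12OCc4ccccc4)C(=O)C[C@H]3O[Si](C)(C)C(C)(C)C
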